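**Strategy.** The tetrahydrofuran (O1, C2–C5; ring B on C2, ring C on C5) is cut at the C2–aryl bond and at the O1–C5 bond. Its two cis aryl/methyl pairs (C2/C3 and C4/C5) flank trans methyls at C3/C4; this is the feature used. A ring-B Grignard reagent adds to an aldehyde under 1,2-induction from the C3 methyl, and the alkoxide at once displaces a benzylic mesylate at C5 with inversion, so an all-trans lactone can supply C3–C5. The precursor is a 4-aryl-4-mesyloxy-2,3-dimethylbutanal whose ring C is an electron-poor aryl tosylate; the aldehyde is unmasked from a terminal alkene only after mesylation. Both side arms are added last.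

Key step: step 12

Remark: vinylmagnesium bromide (3) and (3,4-dimethoxyphenyl)magnesium bromide (24) are taken as bought THF solutions.
Remark: an amide carbonyl γ to the benzylic mesylate would attack C5 through oxygen and invert it, so the aldehyde of 14 is carried as a vinyl group until the mesylate is in place, and the mesylate is made with the anhydride so that no chloride is present.
Remark: with the order O > aryl > C4 > H at C5 unchanged, inversion takes (4R) in 14 to (5S) in 20; C3 of 12 and 13 is S only because the vinyl group ranks below C2.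

Step 1
Reactants: 1 vanillin
Product: 2 4-formyl-2-methoxyphenyl 4-methylbenzenesulfonate (O-tosylvanillin)
Conditions: TsCl, Et3N, DMAP (cat.), CH2Cl2, 0 → 20 °C
Reagents that add atoms: 4-methylbenzenesulfonyl chloride, Cc1ccc(cc1)S(Cl)(=O)=O
Why: O-sulfonylation of the phenol should be clean, and the tosylate both masks the ring-C phenol up to step 13 and makes ring C electron-poor.

Step 2
Reactants: 2 O-tosylvanillin, 3 vinylmagnesium bromide
Product: 5 (R)-1-[3-methoxy-4-(tosyloxy)phenyl]prop-2-en-1-ol, via divinylzinc 4 (not isolated)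
Conditions: 3, ZnCl2, Et2O/THF, 0 °C; 1,4-dioxane, filter (solution of 4); then 2, (2R)-(+)-3-exo-morpholinoisoborneol (5 mol %), toluene, −20 → 0 °C; aq. NH4Cl
Reagents that add atoms: none
Why: Amino-alcohol-catalysed enantioselective addition of an alkenylzinc reagent to an aryl aldehyde, in which the (+)-ligand should direct the vinyl group to the Re face and so set the (R) carbinol centre that becomes C5.

Step 3
Reactants: 5 (R)-allylic alcohol, 6 acryloyl chloride
Product: 7 (R)-1-[3-methoxy-4-(tosyloxy)phenyl]prop-2-en-1-yl prop-2-enoate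
Conditions: Et3N, CH2Cl2, −20 → 0 °C
Reagents that add atoms: none
Why: O-acylation of a secondary alcohol with an acid chloride should proceed with retention, since the C–O bond of the stereocentre is not touched.

Step 4
Reactants: 7 acrylate
Product: 8 (R)-5-[3-methoxy-4-(tosyloxy)phenyl]furan-2(5H)-one
Conditions: second-generation Grubbs catalyst [RuCl2(=CHPh)(PCy3)(H2IMes)] (5 mol %), CH2Cl2 (0.01 M), 40 °C
Reagents that add atoms: none
Why: Ring-closing metathesis of an allyl acrylate to a butenolide with loss of ethene is a standard closure of the five-membered unsaturated lactone and leaves C5 untouched.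

Step 5
Reactants: 8 butenolide
Product: 10 (3R,4R,5R)-3,4-dimethyl-5-[3-methoxy-4-(tosyloxy)phenyl]oxolan-2-one, via lithium lactone enolate 9 (not isolated)
Conditions: Me2CuLi (from MeLi and CuI), Et2O, −78 → −40 °C; then MeI, HMPA, THF, −40 → 0 °C
Reagents that add atoms: lithium dimethylcuprate, [Li+].C[Cu-]C; iodomethane, CI
Why: Tandem cuprate conjugate addition and enolate alkylation, in which the methyl group should add to C4 anti to the C5 aryl group and the enolate should be methylated at C3 anti to the new C4 methyl, giving the all-trans lactone under substrate control.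

Step 6
Reactants: 10 all-trans lactone
Product: 11 (3R,4R,5R)-3,4-dimethyl-5-[3-methoxy-4-(tosyloxy)phenyl]oxolan-2-ol (mixture of anomers)
Conditions: i-Bu2AlH, CH2Cl2, −78 °C; aq. KNaC4H4O6
Reagents that add atoms: none
Why: Partial reduction of a γ-lactone with i-Bu2AlH at −78 °C should stop at the aluminium hemiacetal, and the aryl tosylate is inert to the hydride at this temperature.

Step 7
Reactants: 11 lactol
Product: 12 (1R,2R,3S)-1-[3-methoxy-4-(tosyloxy)phenyl]-2,3-dimethylpent-4-en-1-ol
Conditions: Ph3PCH3Br, KN(SiMe3)2, THF, 0 °C; then 11, 0 → 20 °C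
Reagents that add atoms: methylenetriphenylphosphorane, C=P(c1ccccc1)(c1ccccc1)c1ccccc1
Why: Wittig methylenation of the lactol through its open hydroxy aldehyde should give the terminal alkene, and the mild temperature limits epimerisation of the α-methyl centre.

Step 8
Reactants: 12 alkenol
Product: 13 (1R,2R,3S)-1-[3-methoxy-4-(tosyloxy)phenyl]-2,3-dimethylpent-4-en-1-yl methanesulfonate
Conditions: (MeSO2)2O, Et3N, CH2Cl2, −20 °C
Reagents that add atoms: methanesulfonic anhydride, CS(=O)(=O)OS(C)(=O)=O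
Why: O-sulfonylation proceeds with retention at the carbinol carbon, the anhydride brings no chloride that could displace the benzylic mesylate, and the vinyl group cannot take part as a neighbouring group.

Step 9
Reactants: 13 alkenyl mesylate
Product: 14 (2R,3R,4R)-4-(mesyloxy)-4-[3-methoxy-4-(tosyloxy)phenyl]-2,3-dimethylbutanal
Conditions: O3, CH2Cl2, −78 °C; then PPh3, −78 → 0 °C; used crude
Reagents that add atoms: ozone, [O-][O+]=O
Why: Ozonolysis with reductive work-up should cleave the terminal alkene to the aldehyde under cold, neutral, halide-free conditions that the deactivated benzylic mesylate and the electron-poor ring C tolerate.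

Step 10
Reactants: 15 2-(benzyloxy)phenol
Product: 16 2-(benzyloxy)-4-bromophenol
Conditions: NBS, MeCN, 0 °C
Reagents that add atoms: N-bromosuccinimide, O=C1CCC(=O)N1Br
Why: Electrophilic aromatic bromination should occur para to the free hydroxyl group, the stronger director of the two oxygen substituents.

Step 11
Reactants: 16 2-(benzyloxy)-4-bromophenol
Product: 17 [2-(benzyloxy)-4-bromophenoxy]tri(propan-2-yl)silane
Conditions: i-Pr3SiCl, imidazole, DMF, 20 °C
Reagents that add atoms: chlorotri(propan-2-yl)silane, CC(C)[Si](Cl)(C(C)C)C(C)C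
Why: Imidazole-mediated O-silylation of the phenol gives a bulky silyl ether that survives Grignard formation.

Step 12
Reactants: 14 mesyloxy aldehyde, 17 aryl bromide
Product: 20 (2S,3R,4R,5S)-2-[3-(benzyloxy)-4-(triisopropylsilyloxy)phenyl]-5-[3-methoxy-4-(tosyloxy)phenyl]-3,4-dimethyloxolane, via aryl Grignard reagent 18 (not isolated), via bromomagnesium alkoxide 19 (not isolated)
Conditions: 17, Mg, THF, 45 °C (gives 18, 1.2 equiv); then 14, THF, −78 °C; −78 → 20 °C; aq. NH4Cl
Reagents that add atoms: none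
Why: Magnesium inserts into the C–Br bond of 17, and at −78 °C reagent 18 adds to the aldehyde carbon of 14 through an open Felkin–Anh transition state in which the C3–C4 branch lies anti to the incoming aryl group and the C3 methyl sits beside the carbonyl oxygen, so alkoxide 19 should carry ring B cis to the C3 methyl (C2 = S, set by substrate 1,2-induction). On warming, the alkoxide oxygen attacks C5 from the side opposite the mesylate in a 5-exo-tet intramolecular Williamson etherification, which closes the oxolane and inverts C5 from R to S, so the trans C4/C5 relation becomes cis. The closest known reaction type is the Grignard addition to γ-halo or γ-sulfonyloxy carbonyl compounds that gives tetrahydrofurans in the same flask. The step needs chemoselectivity for the aldehyde over both sulfonates, facial selectivity at C2 and a purely bimolecular substitution at C5. The first is secured by the low temperature and the small excess of 18, the second by the α-methyl stereocentre, and the third by the tosyloxy group para to C5, which disfavours a benzylic cation, together with the five-membered transition state.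

Step 13
Reactants: 20 protected oxolane
Product: 21 2-(benzyloxy)-4-[(2S,3R,4R,5S)-5-(4-hydroxy-3-methoxyphenyl)-3,4-dimethyloxolan-2-yl]phenol
Conditions: KOH, MeOH/THF/H2O, 65 °C; then aq. HCl to pH 6
Reagents that add atoms: none
Why: Alkaline cleavage of the aryl silyl ether and saponification of the aryl sulfonate at sulfur should free both phenols in one operation, while the benzyl ether and the oxolane are inert to base.

Step 14
Reactants: 22 ethyl (S)-lactate
Product: 23 (S)-2-hydroxy-N-methoxy-N-methylpropanamide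
Conditions: MeNH(OMe)·HCl, i-PrMgCl, THF, −20 → 0 °C
Reagents that add atoms: N,O-dimethylhydroxylamine hydrochloride, CNOC.Cl
Why: Aminolysis of the ester by the magnesium amide gives the Weinreb amide, and the stereocentre is protected from enolisation as its magnesium alkoxide.

Step 15
Reactants: 23 Weinreb amide, 24 (3,4-dimethoxyphenyl)magnesium bromide
Product: 25 (S)-1-(3,4-dimethoxyphenyl)-2-hydroxypropan-1-one
Conditions: 24 (3 equiv), THF, 0 → 20 °C; aq. NH4Cl
Reagents that add atoms: none
Why: Weinreb ketone synthesis, in which the aryl Grignard reagent adds once through the stable magnesium chelate and the α-alkoxide keeps the stereocentre from epimerising.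

Step 16
Reactants: 25 α-hydroxy ketone
Product: 26 (S)-1-(3,4-dimethoxyphenyl)-1-oxopropan-2-yl 4-methylbenzenesulfonate
Conditions: TsCl, pyridine, DMAP (cat.), CH2Cl2, 0 °C
Reagents that add atoms: 4-methylbenzenesulfonyl chloride, Cc1ccc(cc1)S(Cl)(=O)=O
Why: O-tosylation with a weak base at 0 °C proceeds with retention and should not enolise the ketone.

Step 17
Reactants: 21 bisphenol, 26 α-tosyloxy ketone
Product: 27 (2R)-2-{2-(benzyloxy)-4-[(2S,3R,4R,5S)-5-(4-{[(2R)-1-(3,4-dimethoxyphenyl)-1-oxopropan-2-yl]oxy}-3-methoxyphenyl)-3,4-dimethyloxolan-2-yl]phenoxy}-1-(3,4-dimethoxyphenyl)propan-1-one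
Conditions: 26 (2.4 equiv), BEMP (2-tert-butylimino-2-diethylamino-1,3-dimethylperhydro-1,3,2-diazaphosphorine, 2.5 equiv), CH2Cl2, 0 → 20 °C
Reagents that add atoms: none
Why: Double Williamson etherification, in which each phenoxide displaces the ketone-activated secondary tosylate by SN2 with inversion, should give the (R) ether carbon in both arms; the metal-free phosphazene base limits enolisation.

Step 18
Reactants: 27 bis(aryloxy ketone)
Product: 28 (1R,2R)-2-{2-(benzyloxy)-4-[(2S,3R,4R,5S)-5-(4-{[(1R,2R)-1-(3,4-dimethoxyphenyl)-1-hydroxypropan-2-yl]oxy}-3-methoxyphenyl)-3,4-dimethyloxolan-2-yl]phenoxy}-1-(3,4-dimethoxyphenyl)propan-1-ol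
Conditions: LiBH(sec-Bu)3 (3 equiv), THF, −78 °C; then H2O
Reagents that add atoms: none
Why: Reduction by a bulky, non-chelating trialkylborohydride under polar Felkin–Anh control, with hydride entering anti to the aryloxy group, should give the threo (1R) carbinol in each arm.

Step 19
Reactants: 28 benzyl ether
Product: 29 manassantin B1, (1R,2R)-1-(3,4-dimethoxyphenyl)-2-{4-[(2S,3R,4R,5S)-5-(4-{[(1R,2R)-1-(3,4-dimethoxyphenyl)-1-hydroxypropan-2-yl]oxy}-3-methoxyphenyl)-3,4-dimethyloxolan-2-yl]-2-hydroxyphenoxy}propan-1-ol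
Conditions: H2 (1 atm), Pd/C (palladium on carbon), EtOAc, 20 °C
Reagents that add atoms: none
Why: Hydrogenolysis of a phenolic benzyl ether is much faster than cleavage of the benzylic carbinol or oxolane C–O bonds, so it should free the ring-B phenol alone.

**Compound list**

1 | vanillin | COc1cc(C=O)ccc1O | starting material
2 | 4-formyl-2-methoxyphenyl 4-methylbenzenesulfonate | COc1cc(C=O)ccc1OS(=O)(=O)c1ccc(C)cc1 | intermediate
3 | vinylmagnesium bromide | C=C[Mg]Br | starting material
4 | divinylzinc | C=C[Zn]C=C | intermediate (not isolated)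
5 | (R)-1-[3-methoxy-4-(tosyloxy)phenyl]prop-2-en-1-ol | C=C[C@@H](O)c1ccc(OS(=O)(=O)c2ccc(C)cc2)c(OC)c1 | intermediate
6 | acryloyl chloride | C=CC(Cl)=O | starting material
7 | (R)-1-[3-methoxy-4-(tosyloxy)phenyl]prop-2-en-1-yl prop-2-enoate | C=C[C@@H](OC(=O)C=C)c1ccc(OS(=O)(=O)c2ccc(C)cc2)c(OC)c1 | intermediate
8 | (R)-5-[3-methoxy-4-(tosyloxy)phenyl]furan-2(5H)-one | O=C1C=C[C@H](c2ccc(OS(=O)(=O)c3ccc(C)cc3)c(OC)c2)O1 | intermediate
9 | lithium (4R,5R)-4-methyl-5-[3-methoxy-4-(tosyloxy)phenyl]-4,5-dihydrofuran-2-olate | [Li+].[O-]C1=C[C@@H](C)[C@H](c2ccc(OS(=O)(=O)c3ccc(C)cc3)c(OC)c2)O1 | intermediate (not isolated)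
10 | (3R,4R,5R)-3,4-dimethyl-5-[3-methoxy-4-(tosyloxy)phenyl]oxolan-2-one | O=C1O[C@@H](c2ccc(OS(=O)(=O)c3ccc(C)cc3)c(OC)c2)[C@H](C)[C@H]1C | intermediate
11 | (3R,4R,5R)-3,4-dimethyl-5-[3-methoxy-4-(tosyloxy)phenyl]oxolan-2-ol | OC1O[C@@H](c2ccc(OS(=O)(=O)c3ccc(C)cc3)c(OC)c2)[C@H](C)[C@H]1C | intermediate
12 | (1R,2R,3S)-1-[3-methoxy-4-(tosyloxy)phenyl]-2,3-dimethylpent-4-en-1-ol | C=C[C@H](C)[C@@H](C)[C@@H](O)c1ccc(OS(=O)(=O)c2ccc(C)cc2)c(OC)c1 | intermediate
13 | (1R,2R,3S)-1-[3-methoxy-4-(tosyloxy)phenyl]-2,3-dimethylpent-4-en-1-yl methanesulfonate | C=C[C@H](C)[C@@H](C)[C@@H](OS(C)(=O)=O)c1ccc(OS(=O)(=O)c2ccc(C)cc2)c(OC)c1 | intermediate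
14 | (2R,3R,4R)-4-(mesyloxy)-4-[3-methoxy-4-(tosyloxy)phenyl]-2,3-dimethylbutanal | O=C[C@H](C)[C@@H](C)[C@@H](OS(C)(=O)=O)c1ccc(OS(=O)(=O)c2ccc(C)cc2)c(OC)c1 | intermediate
15 | 2-(benzyloxy)phenol | Oc1ccccc1OCc1ccccc1 | starting material
16 | 2-(benzyloxy)-4-bromophenol | Oc1ccc(Br)cc1OCc1ccccc1 | intermediate
17 | [2-(benzyloxy)-4-bromophenoxy]tri(propan-2-yl)silane | CC(C)[Si](C(C)C)(C(C)C)Oc1ccc(Br)cc1OCc1ccccc1 | intermediate
18 | [3-(benzyloxy)-4-(triisopropylsilyloxy)phenyl]magnesium bromide | Br[Mg]c1ccc(O[Si](C(C)C)(C(C)C)C(C)C)c(OCc2ccccc2)c1 | intermediate (not isolated)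
19 | bromomagnesium (1S,2R,3R,4R)-1-[3-(benzyloxy)-4-(triisopropylsilyloxy)phenyl]-4-(mesyloxy)-4-[3-methoxy-4-(tosyloxy)phenyl]-2,3-dimethylbutan-1-olate | Br[Mg]O[C@H](c1ccc(O[Si](C(C)C)(C(C)C)C(C)C)c(OCc2ccccc2)c1)[C@H](C)[C@@H](C)[C@@H](OS(C)(=O)=O)c1ccc(OS(=O)(=O)c2ccc(C)cc2)c(OC)c1 | intermediate (not isolated)
20 | (2S,3R,4R,5S)-2-[3-(benzyloxy)-4-(triisopropylsilyloxy)phenyl]-5-[3-methoxy-4-(tosyloxy)phenyl]-3,4-dimethyloxolane | CC(C)[Si](C(C)C)(C(C)C)Oc1ccc(cc1OCc2ccccc2)[C@H]3O[C@H](c4ccc(OS(=O)(=O)c5ccc(C)cc5)c(OC)c4)[C@H](C)[C@H]3C | intermediate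
21 | 2-(benzyloxy)-4-[(2S,3R,4R,5S)-5-(4-hydroxy-3-methoxyphenyl)-3,4-dimethyloxolan-2-yl]phenol | Oc1ccc(cc1OCc2ccccc2)[C@H]3O[C@H](c4ccc(O)c(OC)c4)[C@H](C)[C@H]3C | intermediate
22 | ethyl (S)-lactate | C[C@H](O)C(=O)OCC | starting material
23 | (S)-2-hydroxy-N-methoxy-N-methylpropanamide | C[C@H](O)C(=O)N(C)OC | intermediate
24 | (3,4-dimethoxyphenyl)magnesium bromide | COc1ccc([Mg]Br)cc1OC | starting material
25 | (S)-1-(3,4-dimethoxyphenyl)-2-hydroxypropan-1-one | C[C@H](O)C(=O)c1ccc(OC)c(OC)c1 | intermediate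
26 | (S)-1-(3,4-dimethoxyphenyl)-1-oxopropan-2-yl 4-methylbenzenesulfonate | C[C@H](OS(=O)(=O)c1ccc(C)cc1)C(=O)c1ccc(OC)c(OC)c1 | intermediate
27 | bis[(R)-α-aryloxy ketone], name as in step 17 | COc1ccc(C(=O)[C@@H](C)Oc2ccc([C@H]3O[C@H](c4ccc(O[C@H](C)C(=O)c5ccc(OC)c(OC)c5)c(OC)c4)[C@H](C)[C@H]3C)cc2OCc6ccccc6)cc1OC | intermediate
28 | O-benzyl manassantin B1, name as in step 18 | COc1ccc([C@@H](O)[C@@H](C)Oc2ccc([C@H]3O[C@H](c4ccc(O[C@H](C)[C@H](O)c5ccc(OC)c(OC)c5)c(OC)c4)[C@H](C)[C@H]3C)cc2OCc6ccccc6)cc1OC | intermediate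
29 | manassantin B1 | COc1ccc([C@@H](O)[C@@H](C)Oc2ccc([C@H]3O[C@H](c4ccc(O[C@H](C)[C@H](O)c5ccc(OC)c(OC)c5)c(OC)c4)[C@H](C)[C@H]3C)cc2O)cc1OC | target

**Step count.** Total: 19 steps. Longest linear sequence: 14 steps (steps 1–9, 12, 13, 17, 18, 19); the aryl bromide (steps 10–11) and the side-arm ketone (steps 14–16) are made in parallel.

**Steps most likely to fail**

Step 12. The facial bias of the Grignard addition at C2 may be weak, and C5 may lose its configuration if the benzylic mesylate ionises or is exchanged by bromide before the alkoxide closes; elimination to the styrene is a further drain. The fallback forms the C2–aryl bond on a cyclic oxocarbenium ion, with C5 inverted beforehand. It sets out from lactone 10: aminolysis with MeNH(OMe)·HCl and AlMe3 gives (2R,3R,4R)-4-hydroxy-N-methoxy-4-[3-methoxy-4-(tosyloxy)phenyl]-N,2,3-trimethylbutanamide F1. Methanesulfonic anhydride and Et3N give its 4-methanesulfonate F2, which should close through the amide oxygen with inversion at the benzylic carbon and give, on aqueous work-up, (3R,4R,5S)-3,4-dimethyl-5-[3-methoxy-4-(tosyloxy)phenyl]oxolan-2-one F3. Reduction with i-Bu2AlH gives the lactol (3R,4R,5S)-3,4-dimethyl-5-[3-methoxy-4-(tosyloxy)phenyl]oxolan-2-ol F4, and benzenesulfinic acid with CaCl2 converts it into (3R,4R,5S)-3,4-dimethyl-5-[3-methoxy-4-(tosyloxy)phenyl]-2-(phenylsulfonyl)oxolane F5. Reagent 18 with ZnBr2 gives [3-(benzyloxy)-4-(triisopropylsilyloxy)phenyl]zinc bromide F6, which replaces the sulfinate through the oxocarbenium ion; it is expected to enter on the face away from the C4 methyl and the C5 aryl group. The sequence comes back to the route at 20.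

Step 2. A salt-promoted, uncatalysed vinyl transfer may erode the enantiomeric purity of 5, and the electron-poor aldehyde makes this background reaction faster. The fallback separates C–C bond formation from the setting of the stereocentre. It sets out from 2: addition of vinylmagnesium bromide 3 gives racemic 1-[3-methoxy-4-(tosyloxy)phenyl]prop-2-en-1-ol F7. A Sharpless kinetic resolution (Ti(OiPr)4, D-(−)-diisopropyl tartrate, t-BuOOH 0.6 equiv, 4 Å sieves, CH2Cl2, −20 °C) should epoxidise the (S)-enantiomer to (R)-[3-methoxy-4-(tosyloxy)phenyl][(S)-oxiran-2-yl]methanol F8 and leave the (R)-alcohol, at the cost of half the material. It comes back to the route at 5.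

Step 9. Ozone may attack the aromatic ring, and the benzylic mesylate may be lost by solvolysis, elimination or alkylation of the phosphine while the ozonide is reduced and the aldehyde is isolated. The fallback reaches the aldehyde by oxidation of a masked primary alcohol instead of alkene cleavage. It sets out from lactone 10: LiBH4 gives (1R,2R,3R)-1-[3-methoxy-4-(tosyloxy)phenyl]-2,3-dimethylbutane-1,4-diol F9. Chlorotriethylsilane and imidazole at −40 °C silylate the primary hydroxyl to give (1R,2R,3R)-1-[3-methoxy-4-(tosyloxy)phenyl]-2,3-dimethyl-4-(triethylsilyloxy)butan-1-ol F10. Methanesulfonic anhydride and Et3N give (1R,2R,3R)-1-[3-methoxy-4-(tosyloxy)phenyl]-2,3-dimethyl-4-(triethylsilyloxy)butyl methanesulfonate F11. Swern conditions ((COCl)2, DMSO, then Et3N, −78 → −30 °C) oxidise the primary triethylsilyl ether directly to the aldehyde. It comes back to the route at 14.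

**Further compounds**

F1 | step 12 | (2R,3R,4R)-4-hydroxy-N-methoxy-4-[3-methoxy-4-(tosyloxy)phenyl]-N,2,3-trimethylbutanamide | CON(C)C(=O)[C@H](C)[C@@H](C)[C@@H](O)c1ccc(OS(=O)(=O)c2ccc(C)cc2)c(OC)c1
F2 | step 12 | (1R,2R,3R)-4-[methoxy(methyl)amino]-1-[3-methoxy-4-(tosyloxy)phenyl]-2,3-dimethyl-4-oxobutyl methanesulfonate | CON(C)C(=O)[C@H](C)[C@@H](C)[C@@H](OS(C)(=O)=O)c1ccc(OS(=O)(=O)c2ccc(C)cc2)c(OC)c1
F3 | step 12 | (3R,4R,5S)-3,4-dimethyl-5-[3-methoxy-4-(tosyloxy)phenyl]oxolan-2-one | O=C1O[C@H](c2ccc(OS(=O)(=O)c3ccc(C)cc3)c(OC)c2)[C@H](C)[C@H]1C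
F4 | step 12 | (3R,4R,5S)-3,4-dimethyl-5-[3-methoxy-4-(tosyloxy)phenyl]oxolan-2-ol | OC1O[C@H](c2ccc(OS(=O)(=O)c3ccc(C)cc3)c(OC)c2)[C@H](C)[C@H]1C
F5 | step 12 | (3R,4R,5S)-3,4-dimethyl-5-[3-methoxy-4-(tosyloxy)phenyl]-2-(phenylsulfonyl)oxolane | O=S(=O)(c1ccccc1)C1O[C@H](c2ccc(OS(=O)(=O)c3ccc(C)cc3)c(OC)c2)[C@H](C)[C@H]1C
F6 | step 12 | [3-(benzyloxy)-4-(triisopropylsilyloxy)phenyl]zinc bromide | Br[Zn]c1ccc(O[Si](C(C)C)(C(C)C)C(C)C)c(OCc2ccccc2)c1
F7 | step 2 | racemic 1-[3-methoxy-4-(tosyloxy)phenyl]prop-2-en-1-ol | C=CC(O)c1ccc(OS(=O)(=O)c2ccc(C)cc2)c(OC)c1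
F8 | step 2 | (R)-[3-methoxy-4-(tosyloxy)phenyl][(S)-oxiran-2-yl]methanol | O[C@H](c1ccc(OS(=O)(=O)c2ccc(C)cc2)c(OC)c1)[C@@H]1CO1
F9 | step 9 | (1R,2R,3R)-1-[3-methoxy-4-(tosyloxy)phenyl]-2,3-dimethylbutane-1,4-diol | OC[C@H](C)[C@@H](C)[C@@H](O)c1ccc(OS(=O)(=O)c2ccc(C)cc2)c(OC)c1
F10 | step 9 | (1R,2R,3R)-1-[3-methoxy-4-(tosyloxy)phenyl]-2,3-dimethyl-4-(triethylsilyloxy)butan-1-ol | CC[Si](CC)(CC)OC[C@H](C)[C@@H](C)[C@@H](O)c1ccc(OS(=O)(=O)c2ccc(C)cc2)c(OC)c1
F11 | step 9 | (1R,2R,3R)-1-[3-methoxy-4-(tosyloxy)phenyl]-2,3-dimethyl-4-(triethylsilyloxy)butyl methanesulfonate | CC[Si](CC)(CC)OC[C@H](C)[C@@H](C)[C@@H](OS(C)(=O)=O)c1ccc(OS(=O)(=O)c2ccc(C)cc2)c(OC)c1
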